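**Retrosynthetic overview**
- Last bond: linker CH2 to the ring CH of the hydroazulene, by copper-catalysed anti SN2' coupling of a western alkylborane with an eastern cyclic allylic phosphate; this also sets that stereocenter and places the ring alkene.
- Western bicycle: oxepane, then cyclohexane, then a temporary cyclic carbonate, closed in one Lewis-acid cascade of a bis-epoxide made by Shi epoxidation of (2Z,6Z)-farnesyl tert-butyl carbonate.
- Eastern bicycle: cyclopentane first (stereocenter from asymmetric CuH conjugate reduction of an achiral cyclopentenone), then the cycloheptenone by intramolecular enolate opening of a cyclopentene epoxide (sets the cis fusion and the tertiary alcohol).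
- Ring order: oxepane → cyclohexane (west); cyclopentane → cycloheptene (east); fragments joined last, no protecting groups.

The SMILES was read as cis-fused in both bicycles, and the route is built for exactly that configuration.

Assumption: (2Z,6Z)-farnesol (1) is bought as the single geometric isomer, and the facial sense of the Shi ketone and of the CuH/p-tol-BINAP reduction follows the accepted models (the antipodal catalyst is used if it proves reversed).

**Step 1**
Reactants: 1 (2Z,6Z)-3,7,11-trimethyldodeca-2,6,10-trien-1-ol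
Product: 2 tert-butyl (2Z,6Z)-3,7,11-trimethyldodeca-2,6,10-trien-1-yl carbonate
Conditions: Boc2O, 1-methylimidazole (cat.), toluene, rt
Reagents that add atoms: di-tert-butyl dicarbonate CC(C)(C)OC(=O)OC(=O)OC(C)(C)C
Why: Nucleophile-catalysed O-acylation of the primary allylic alcohol installs the tert-butyl carbonate that later acts as the internal oxygen nucleophile; no stereocenter is formed.

**Step 2**
Reactants: 2 tert-butyl (2Z,6Z)-3,7,11-trimethyldodeca-2,6,10-trien-1-yl carbonate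
Product: 3 tert-butyl (2Z)-3-methyl-5-[(2R,3S)-3-methyl-3-[2-[(2R)-3,3-dimethyloxiran-2-yl]ethyl]oxiran-2-yl]pent-2-en-1-yl carbonate
Conditions: Shi ketone (1,2:4,5-di-O-isopropylidene-D-erythro-2,3-hexodiulo-2,6-pyranose, from D-fructose, 0.3 equiv), KHSO5 (as the triple salt 2KHSO5·KHSO4·K2SO4), K2CO3, Bu4NHSO4 (cat.), MeCN/(MeO)2CH2/aq Na2B4O7 buffer, 0 °C
Reagents that add atoms: potassium peroxymonosulfate [K+].[O-]S(=O)(=O)OO
Why: Shi asymmetric epoxidation (chiral dioxirane, spiro transition state) epoxidizes the two electron-rich trisubstituted alkenes and spares the deactivated allylic-carbonate alkene, setting (R) at each CH carbon and hence (2R,3S) on the oxirane from the 6Z alkene, the first stereocenters of the western half.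

**Step 3**
Reactants: 3 tert-butyl (2Z)-3-methyl-5-[(2R,3S)-3-methyl-3-[2-[(2R)-3,3-dimethyloxiran-2-yl]ethyl]oxiran-2-yl]pent-2-en-1-yl carbonate
Product: 4 cyclic carbonate (1,3-dioxan-2-one bridging the 6-CH2O and 7-O oxygens) of (3R,5aS,6R,7R,9aR)-6-(hydroxymethyl)-2,2,5a,7-tetramethyldecahydro-1-benzoxepine-3,7-diol
Conditions: BF3·OEt2 (0.3 equiv), CH2Cl2, −78 to −40 °C
Reagents that add atoms: none
Why: Proposed new method: activation of the terminal epoxide lets the internal epoxide oxygen attack its tertiary carbon (bicyclic epoxonium, oxepane), the Z alkene then opens the epoxonium at the quaternary carbon with inversion through a chair (Stork–Eschenmoser anti addition) and the nascent tertiary cation is captured anti by the carbonate carbonyl oxygen with loss of isobutene faster than ring inversion, so the ring fusion, C6 and C7 are all set stereospecifically; the closest known reactions are Lewis-acid tandem oxa-/carbacyclizations of (E)-bis-epoxides ending in alkenes or enol silanes and tert-butyl-carbonate-terminated polyepoxide cascades.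

**Step 4**
Reactants: 4 cyclic carbonate of (3R,5aS,6R,7R,9aR)-6-(hydroxymethyl)-2,2,5a,7-tetramethyldecahydro-1-benzoxepine-3,7-diol
Product: 5 (3R,5aS,6R,7R,9aR)-6-(hydroxymethyl)-2,2,5a,7-tetramethyldecahydro-1-benzoxepine-3,7-diol
Conditions: K2CO3 (0.2 equiv), MeOH, rt
Reagents that add atoms: none
Why: Base-catalysed transesterification (methanolysis) of the cyclic carbonate frees the primary and tertiary hydroxyls without touching a stereocenter.

**Step 5**
Reactants: 5 (3R,5aS,6R,7R,9aR)-6-(hydroxymethyl)-2,2,5a,7-tetramethyldecahydro-1-benzoxepine-3,7-diol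
Product: 6 (5aS,6S,7R,9aR)-7-hydroxy-2,2,5a,7-tetramethyl-3-oxodecahydro-1-benzoxepine-6-carbaldehyde
Conditions: Dess–Martin periodinane (2.5 equiv), CH2Cl2, 0 °C to rt
Reagents that add atoms: none
Why: Dess–Martin oxidation converts the primary alcohol to the aldehyde and the secondary alcohol to the ketone in one operation while the tertiary alcohol is inert, and the alpha carbon, flanked by two fully substituted carbons, does not epimerize under these neutral conditions.

**Step 6**
Reactants: 6 (5aS,6S,7R,9aR)-7-hydroxy-2,2,5a,7-tetramethyl-3-oxodecahydro-1-benzoxepine-6-carbaldehyde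
Product: 7 (5aS,6S,7R,9aR)-6-ethenyl-7-hydroxy-2,2,5a,7-tetramethyloctahydro-1-benzoxepin-3(2H)-one
Conditions: Ph3PCH3Br, KN(SiMe3)2, THF, −78 to 0 °C
Reagents that add atoms: methyltriphenylphosphonium bromide C[P+](c1ccccc1)(c1ccccc1)c1ccccc1.[Br-]
Why: Wittig methylenation is selective for the aldehyde over the hindered alpha-alkoxy ketone at low temperature and gives the vinyl group that carries both linker carbons.

**Step 7**
Reactants: 8 3-ethoxycyclopent-2-en-1-one; 9 methyl 2-methylpropanoate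
Product: 11 methyl 2-methyl-2-(3-oxocyclopent-1-en-1-yl)propanoate, via tertiary alcohol adduct 10 (not isolated)
Conditions: 9, LiN(i-Pr)2, THF, −78 °C; then 8, −78 to 0 °C; then 1 M aq HCl, rt
Reagents that add atoms: water O
Why: Stork–Danheiser sequence, in which 1,2-addition of the ester enolate to the vinylogous ester and acid hydrolysis/dehydration gives the achiral 3-substituted cyclopentenone carrying the future gem-dimethyl carbon.

**Step 8**
Reactants: 11 methyl 2-methyl-2-(3-oxocyclopent-1-en-1-yl)propanoate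
Product: 13 methyl 2-methyl-2-[(1S)-3-(trifluoromethylsulfonyloxy)cyclopent-2-en-1-yl]propanoate, via diphenylsilyl enol ether 12 (not isolated)
Conditions: CuCl (5 mol%), NaOt-Bu (5 mol%), (S)-p-tol-BINAP (5 mol%), Ph2SiH2, toluene, 0 °C; then CsF, PhNTf2, DME, rt
Reagents that add atoms: N-phenylbis(trifluoromethanesulfonimide) O=S(=O)(N(c1ccccc1)S(=O)(=O)C(F)(F)F)C(F)(F)F
Why: Copper hydride asymmetric conjugate reduction (ligand-controlled hydride delivery to one face of the beta carbon) sets the first eastern stereocenter and gives the regiodefined silyl enol ether, which fluoride and PhNTf2 convert into the enol triflate.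

**Step 9**
Reactants: 13 methyl 2-methyl-2-[(1S)-3-(trifluoromethylsulfonyloxy)cyclopent-2-en-1-yl]propanoate
Product: 14 methyl 2-methyl-2-[(1S)-3-methylcyclopent-2-en-1-yl]propanoate
Conditions: MeMgBr, Fe(acac)3 (5 mol%), THF/NMP, −30 °C
Reagents that add atoms: methylmagnesium bromide C[Mg]Br
Why: Iron-catalysed Kumada-type cross-coupling of the alkenyl triflate installs the methyl of the future tertiary carbinol without touching the hindered ester.

**Step 10**
Reactants: 14 methyl 2-methyl-2-[(1S)-3-methylcyclopent-2-en-1-yl]propanoate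
Product: 15 2-methyl-2-[(1S)-3-methylcyclopent-2-en-1-yl]propanal
Conditions: i-Bu2AlH (1.1 equiv), CH2Cl2, −78 °C
Reagents that add atoms: none
Why: Partial reduction of the alpha-quaternary methyl ester stops at the aldehyde through the stable aluminium hemiacetal at low temperature.

**Step 11**
Reactants: 15 2-methyl-2-[(1S)-3-methylcyclopent-2-en-1-yl]propanal
Product: 16 methyl (2Z)-2,4-dimethyl-4-[(1S)-3-methylcyclopent-2-en-1-yl]pent-2-enoate
Conditions: (CF3CH2O)2P(O)CH(CH3)CO2Me, KN(SiMe3)2, 18-crown-6, THF, −78 °C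
Reagents that add atoms: methyl 2-[bis(2,2,2-trifluoroethoxy)phosphoryl]propanoate COC(=O)C(C)P(=O)(OCC(F)(F)F)OCC(F)(F)F
Why: The Still–Gennari variant of the Horner–Wadsworth–Emmons reaction gives the Z trisubstituted enoate under kinetic control, the geometry the seven-membered ring needs.

**Step 12**
Reactants: 16 methyl (2Z)-2,4-dimethyl-4-[(1S)-3-methylcyclopent-2-en-1-yl]pent-2-enoate
Product: 18 (3Z)-3,5-dimethyl-5-[(1S)-3-methylcyclopent-2-en-1-yl]hex-3-en-2-one, via alpha-silyl ketone 17 (not isolated)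
Conditions: Me3SiCH2Li (2.2 equiv), pentane/THF, 0 °C; then MeOH, rt
Reagents that add atoms: (trimethylsilyl)methyllithium [Li]C[Si](C)(C)C
Why: Acyl substitution by (trimethylsilyl)methyllithium stops at the ketone stage because the alpha-silyl ketone is held as its enolate, and methanolysis of the C–Si bond leaves the methyl ketone with the Z alkene intact.

**Step 13**
Reactants: 18 (3Z)-3,5-dimethyl-5-[(1S)-3-methylcyclopent-2-en-1-yl]hex-3-en-2-one
Product: 19 (3Z)-3,5-dimethyl-5-[(1R,2R,5S)-5-methyl-6-oxabicyclo[3.1.0]hexan-2-yl]hex-3-en-2-one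
Conditions: m-CPBA, CH2Cl2, 0 °C
Reagents that add atoms: 3-chloroperbenzoic acid OOC(=O)c1cccc(Cl)c1
Why: Prilezhaev epoxidation picks the electron-rich ring alkene over the enone and occurs anti to the bulky quaternary side chain, which puts the oxygen on the face that becomes the tertiary alcohol.

**Step 14**
Reactants: 19 (3Z)-3,5-dimethyl-5-[(1R,2R,5S)-5-methyl-6-oxabicyclo[3.1.0]hexan-2-yl]hex-3-en-2-one
Product: 20 (1S,3aS,8aS)-1-hydroxy-1,4,4,6-tetramethyl-2,3,3a,4,8,8a-hexahydroazulen-7(1H)-one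
Conditions: KOt-Bu (0.3 equiv), t-BuOH/THF, 50 °C
Reagents that add atoms: none
Why: Intramolecular SN2 opening of the epoxide at its secondary carbon by the potassium enolate of the methyl ketone (7-exo-tet, helped by the Z enone and the gem-dimethyl group) closes the cycloheptenone, and the inversion puts the new C–C bond cis to the side chain (cis ring fusion) and leaves the tertiary alcohol trans to it.

**Step 15**
Reactants: 20 (1S,3aS,8aS)-1-hydroxy-1,4,4,6-tetramethyl-2,3,3a,4,8,8a-hexahydroazulen-7(1H)-one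
Product: 21 (1S,3aS,7R,8aS)-1,4,4,6-tetramethyl-1,2,3,3a,4,7,8,8a-octahydroazulene-1,7-diol
Conditions: NaBH4, CeCl3·7H2O, MeOH, −40 °C
Reagents that add atoms: none
Why: Luche 1,2-reduction, with hydride expected on the convex face of the cis-fused bicycle (the face of the ring-fusion hydrogens), gives the (7R) allylic alcohol.

**Step 16**
Reactants: 21 (1S,3aS,7R,8aS)-1,4,4,6-tetramethyl-1,2,3,3a,4,7,8,8a-octahydroazulene-1,7-diol
Product: 22 diethyl (1S,3aS,7S,8aS)-1-hydroxy-1,4,4,6-tetramethyl-1,2,3,3a,4,7,8,8a-octahydroazulen-7-yl phosphate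
Conditions: (EtO)2P(O)OH, PPh3, DIAD, THF, 0 °C
Reagents that add atoms: diethyl hydrogen phosphate CCOP(=O)(O)OCC
Why: The Mitsunobu reaction inverts the secondary allylic carbinol to the (7S) phosphate needed for anti SN2' substitution, and the tertiary alcohol does not react.

**Step 17**
Reactants: 7 (5aS,6S,7R,9aR)-6-ethenyl-7-hydroxy-2,2,5a,7-tetramethyloctahydro-1-benzoxepin-3(2H)-one; 22 diethyl (1S,3aS,7S,8aS)-1-hydroxy-1,4,4,6-tetramethyl-1,2,3,3a,4,7,8,8a-octahydroazulen-7-yl phosphate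
Product: 24 (5aS,6S,7R,9aR)-7-hydroxy-6-[2-[(1S,3aS,5R,8aS)-1-hydroxy-1,4,4,6-tetramethyl-1,2,3,3a,4,5,8,8a-octahydroazulen-5-yl]ethyl]-2,2,5a,7-tetramethyloctahydro-1-benzoxepin-3(2H)-one, via alkylborane 23 (not isolated)
Conditions: 7, 9-BBN (9-borabicyclo[3.3.1]nonane, 1.2 equiv), THF, 0 °C to rt; then KOt-Bu, CuOAc (10 mol%), 22, THF, 50 °C
Reagents that add atoms: none
Why: Anti-Markovnikov hydroboration of the vinyl group followed by copper-catalysed gamma-selective allyl–alkyl coupling of the alkyl-9-BBN with the allylic phosphate (SN2', anti to the leaving group) forms the linker bond on the face opposite the phosphate, sets C5 of the azulene and moves the alkene into its final position.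

**Compound list**
1 | (2Z,6Z)-3,7,11-trimethyldodeca-2,6,10-trien-1-ol ((2Z,6Z)-farnesol) | OC/C=C(/C)CC/C=C(/C)CCC=C(C)C | starting material
2 | tert-butyl (2Z,6Z)-3,7,11-trimethyldodeca-2,6,10-trien-1-yl carbonate | CC(C)(C)OC(=O)OC/C=C(/C)CC/C=C(/C)CCC=C(C)C | intermediate
3 | tert-butyl (2Z)-3-methyl-5-[(2R,3S)-3-methyl-3-[2-[(2R)-3,3-dimethyloxiran-2-yl]ethyl]oxiran-2-yl]pent-2-en-1-yl carbonate | CC(C)(C)OC(=O)OC/C=C(/C)CC[C@H]1O[C@@]1(C)CC[C@H]1OC1(C)C | intermediate
4 | cyclic carbonate (1,3-dioxan-2-one bridging the 6-CH2O and 7-O oxygens, 3-OH free) of (3R,5aS,6R,7R,9aR)-6-(hydroxymethyl)-2,2,5a,7-tetramethyldecahydro-1-benzoxepine-3,7-diol; cis-fused oxepane/cyclohexane | O=C1OC[C@H]2[C@]3(C)CC[C@@H](O)C(C)(C)O[C@@H]3CC[C@@]2(C)O1 | intermediate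
5 | (3R,5aS,6R,7R,9aR)-6-(hydroxymethyl)-2,2,5a,7-tetramethyldecahydro-1-benzoxepine-3,7-diol | OC[C@H]1[C@]2(C)CC[C@@H](O)C(C)(C)O[C@@H]2CC[C@@]1(C)O | intermediate
6 | (5aS,6S,7R,9aR)-7-hydroxy-2,2,5a,7-tetramethyl-3-oxodecahydro-1-benzoxepine-6-carbaldehyde | O=C[C@H]1[C@]2(C)CCC(=O)C(C)(C)O[C@@H]2CC[C@@]1(C)O | intermediate
7 | (5aS,6S,7R,9aR)-6-ethenyl-7-hydroxy-2,2,5a,7-tetramethyloctahydro-1-benzoxepin-3(2H)-one (western fragment) | C=C[C@H]1[C@]2(C)CCC(=O)C(C)(C)O[C@@H]2CC[C@@]1(C)O | intermediate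
8 | 3-ethoxycyclopent-2-en-1-one | CCOC1=CC(=O)CC1 | starting material
9 | methyl 2-methylpropanoate (methyl isobutyrate) | COC(=O)C(C)C | starting material
10 | methyl 2-(3-ethoxy-1-hydroxycyclopent-2-en-1-yl)-2-methylpropanoate (racemic 1,2-adduct) | CCOC1=CC(O)(CC1)C(C)(C)C(=O)OC | intermediate
11 | methyl 2-methyl-2-(3-oxocyclopent-1-en-1-yl)propanoate | COC(=O)C(C)(C)C1=CC(=O)CC1 | intermediate
12 | methyl 2-[(1S)-3-(diphenylsilyloxy)cyclopent-2-en-1-yl]-2-methylpropanoate | COC(=O)C(C)(C)[C@H]1CCC(O[SiH](c2ccccc2)c2ccccc2)=C1 | intermediate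
13 | methyl 2-methyl-2-[(1S)-3-(trifluoromethylsulfonyloxy)cyclopent-2-en-1-yl]propanoate | COC(=O)C(C)(C)[C@H]1CCC(OS(=O)(=O)C(F)(F)F)=C1 | intermediate
14 | methyl 2-methyl-2-[(1S)-3-methylcyclopent-2-en-1-yl]propanoate | COC(=O)C(C)(C)[C@H]1CCC(C)=C1 | intermediate
15 | 2-methyl-2-[(1S)-3-methylcyclopent-2-en-1-yl]propanal | O=CC(C)(C)[C@H]1CCC(C)=C1 | intermediate
16 | methyl (2Z)-2,4-dimethyl-4-[(1S)-3-methylcyclopent-2-en-1-yl]pent-2-enoate | COC(=O)/C(C)=C\C(C)(C)[C@H]1CCC(C)=C1 | intermediate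
17 | (3Z)-3,5-dimethyl-5-[(1S)-3-methylcyclopent-2-en-1-yl]-1-(trimethylsilyl)hex-3-en-2-one | C[Si](C)(C)CC(=O)/C(C)=C\C(C)(C)[C@H]1CCC(C)=C1 | intermediate
18 | (3Z)-3,5-dimethyl-5-[(1S)-3-methylcyclopent-2-en-1-yl]hex-3-en-2-one | CC(=O)/C(C)=C\C(C)(C)[C@H]1CCC(C)=C1 | intermediate
19 | (3Z)-3,5-dimethyl-5-[(1R,2R,5S)-5-methyl-6-oxabicyclo[3.1.0]hexan-2-yl]hex-3-en-2-one (epoxide anti to the side chain) | CC(=O)/C(C)=C\C(C)(C)[C@H]1CC[C@]2(C)O[C@H]12 | intermediate
20 | (1S,3aS,8aS)-1-hydroxy-1,4,4,6-tetramethyl-2,3,3a,4,8,8a-hexahydroazulen-7(1H)-one (cis-fused) | O=C1C[C@H]2[C@H](CC[C@]2(C)O)C(C)(C)C=C1C | intermediate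
21 | (1S,3aS,7R,8aS)-1,4,4,6-tetramethyl-1,2,3,3a,4,7,8,8a-octahydroazulene-1,7-diol | O[C@@H]1C[C@H]2[C@H](CC[C@]2(C)O)C(C)(C)C=C1C | intermediate
22 | diethyl (1S,3aS,7S,8aS)-1-hydroxy-1,4,4,6-tetramethyl-1,2,3,3a,4,7,8,8a-octahydroazulen-7-yl phosphate (eastern fragment) | CCOP(=O)(OCC)O[C@H]1C[C@H]2[C@H](CC[C@]2(C)O)C(C)(C)C=C1C | intermediate
23 | (5aS,6S,7R,9aR)-6-[2-(9-borabicyclo[3.3.1]nonan-9-yl)ethyl]-7-hydroxy-2,2,5a,7-tetramethyloctahydro-1-benzoxepin-3(2H)-one | C(C[C@H]1[C@]2(C)CCC(=O)C(C)(C)O[C@@H]2CC[C@@]1(C)O)B1C2CCCC1CCC2 | intermediate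
24 | (5aS,6S,7R,9aR)-7-hydroxy-6-[2-[(1S,3aS,5R,8aS)-1-hydroxy-1,4,4,6-tetramethyl-1,2,3,3a,4,5,8,8a-octahydroazulen-5-yl]ethyl]-2,2,5a,7-tetramethyloctahydro-1-benzoxepin-3(2H)-one | CC1=CC[C@H]2[C@H](CC[C@]2(C)O)C(C)(C)[C@@H]1CC[C@H]1[C@]2(C)CCC(=O)C(C)(C)O[C@@H]2CC[C@@]1(C)O | target

**Step count and risks**
Total: 17 steps. Longest linear sequence: 11 steps (8 and 9 to 24, steps 7 to 17); the western branch is 6 steps before the union.

The three steps most likely to fail:

Step 3 (the proposed new cascade; the allylic-carbonate alkene is a weak nucleophile and the chair has an axial ring bond). Fallback with known chemistry, setting out from 3: the oxepane and cyclohexane are closed first by the established silyl-triflate tandem oxa-/carbacyclization that ends by proton loss (Me3SiOTf, 2,6-di-tert-butyl-4-methylpyridine, CH2Cl2, −78 °C, dilute acid work-up), giving tert-butyl carbonate exocyclic alkene F1. Iodocarbonate cyclization (IBr, toluene, −80 °C) then closes the cyclic carbonate onto the methylene group to give iodomethyl carbonate F2, and radical deiodination (Bu3SnH, AIBN, toluene, 80 °C) comes back to the route at 4.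

Step 14 (a simple ketone enolate must open a trisubstituted epoxide in a 7-exo mode). Fallback, setting out from 16: Claisen-type condensation with LiCH2SO2Ph (THF, −78 °C) gives beta-keto sulfone F3, and m-CPBA gives its epoxide F4 with the same facial selectivity. The doubly stabilized carbanion then opens the epoxide under mild base (Cs2CO3, DMF, 50 °C) to alpha-sulfonyl cycloheptenone F5, and reductive desulfonylation (SmI2, THF/MeOH, −78 °C) comes back to the route at 20.

Step 17 (SN2' attack at a ring carbon next to a quaternary center; 9-BBN must leave the ketone alone). Fallback, setting out from 21 and 6: O-alkylation of the secondary alkoxide (KH, Bu3SnCH2I, THF) gives stannylmethyl ether F6, and tin–lithium exchange (n-BuLi, THF, −78 °C) triggers the [2,3]-Wittig–Still rearrangement, which transfers CH2OH suprafacially to C5 and gives homoallylic alcohol F7. Mitsunobu thioetherification with 1-phenyl-1H-tetrazole-5-thiol (PPh3, DIAD) gives sulfide F8, and (NH4)6Mo7O24/H2O2 in EtOH gives sulfone F9. Julia–Kocienski olefination of F9 with 6 (KN(SiMe3)2, THF, −78 °C) gives (E)-alkene F10, and selective hydrogenation of the disubstituted alkene (H2, RhCl(PPh3)3, benzene) comes back to the route at 24.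

**Further compounds**
F1 | step 3 | tert-butyl [(3R,5aS,6R,9aR)-3-hydroxy-2,2,5a-trimethyl-7-methylidenedecahydro-1-benzoxepin-6-yl]methyl carbonate | CC(C)(C)OC(=O)OC[C@H]1[C@]2(C)CC[C@@H](O)C(C)(C)O[C@@H]2CCC1=C
F2 | step 3 | 7-(iodomethyl) analogue of cyclic carbonate 4 (same configuration at every center) | O=C1OC[C@H]2[C@]3(C)CC[C@@H](O)C(C)(C)O[C@@H]3CC[C@@]2(CI)O1
F3 | step 14 | (3Z)-3,5-dimethyl-5-[(1S)-3-methylcyclopent-2-en-1-yl]-1-(phenylsulfonyl)hex-3-en-2-one | O=C(CS(=O)(=O)c1ccccc1)/C(C)=C\C(C)(C)[C@H]1CCC(C)=C1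
F4 | step 14 | (3Z)-3,5-dimethyl-5-[(1R,2R,5S)-5-methyl-6-oxabicyclo[3.1.0]hexan-2-yl]-1-(phenylsulfonyl)hex-3-en-2-one | O=C(CS(=O)(=O)c1ccccc1)/C(C)=C\C(C)(C)[C@H]1CC[C@]2(C)O[C@H]12
F5 | step 14 | (1S,3aS,8aS)-1-hydroxy-1,4,4,6-tetramethyl-8-(phenylsulfonyl)-2,3,3a,4,8,8a-hexahydroazulen-7(1H)-one (C8 epimers) | O=C1C(S(=O)(=O)c3ccccc3)[C@H]2[C@H](CC[C@]2(C)O)C(C)(C)C=C1C
F6 | step 17 | (1S,3aS,7R,8aS)-1,4,4,6-tetramethyl-7-[(tributylstannyl)methoxy]-1,2,3,3a,4,7,8,8a-octahydroazulen-1-ol | CCCC[Sn](CCCC)(CCCC)CO[C@@H]1C[C@H]2[C@H](CC[C@]2(C)O)C(C)(C)C=C1C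
F7 | step 17 | (1S,3aS,5R,8aS)-5-(hydroxymethyl)-1,4,4,6-tetramethyl-1,2,3,3a,4,5,8,8a-octahydroazulen-1-ol | CC1=CC[C@H]2[C@H](CC[C@]2(C)O)C(C)(C)[C@@H]1CO
F8 | step 17 | (1S,3aS,5R,8aS)-1,4,4,6-tetramethyl-5-[(1-phenyl-1H-tetrazol-5-yl)sulfanylmethyl]-1,2,3,3a,4,5,8,8a-octahydroazulen-1-ol | CC1=CC[C@H]2[C@H](CC[C@]2(C)O)C(C)(C)[C@@H]1CSc1nnnn1-c1ccccc1
F9 | step 17 | (1S,3aS,5R,8aS)-1,4,4,6-tetramethyl-5-[(1-phenyl-1H-tetrazol-5-yl)sulfonylmethyl]-1,2,3,3a,4,5,8,8a-octahydroazulen-1-ol | CC1=CC[C@H]2[C@H](CC[C@]2(C)O)C(C)(C)[C@@H]1CS(=O)(=O)c1nnnn1-c1ccccc1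
F10 | step 17 | (5aS,6S,7R,9aR)-7-hydroxy-6-[(E)-2-[(1S,3aS,5R,8aS)-1-hydroxy-1,4,4,6-tetramethyl-1,2,3,3a,4,5,8,8a-octahydroazulen-5-yl]ethenyl]-2,2,5a,7-tetramethyloctahydro-1-benzoxepin-3(2H)-one | CC1=CC[C@H]2[C@H](CC[C@]2(C)O)C(C)(C)[C@@H]1/C=C/[C@H]1[C@]2(C)CCC(=O)C(C)(C)O[C@@H]2CC[C@@]1(C)O
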